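Take a small charge: one molecule of starting material in the dusk flask, 1.0 M of it with 2.50 M of partner at 0 °C. Partner is in excess, so starting material is the limiting reagent, and I ask at which fork each molecule ends up. The flask is the sum of those chances.

| setting | dusk | midnight | flask |
|---|---|---|---|
| starting material | 1 M | 1 M | 1.0 M |
| partner | 2.5 M | 2.5 M | 2.50 M |
| temperature | 0 °C | −15 °C | 0 °C |
| remark | the very flask that is asked about, followed so far | run made earlier |  |
| time |  |  | 2.0 h |

| run | time / min | target / % |
|---|---|---|
| dusk | 25.0 | 17.1 |
| dusk | 50.0 | 17.4 |
| dusk | 80.0 | 15.6 |
| dusk | 90.0 | 17.4 |
| dusk | 120 | 16.2 |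
| midnight | 50.0 | 2.8 |
| midnight | 120 | 2.7 |
| midnight | 180 | 3.0 |
| midnight | 240 | 2.2 |

(readings scatter by 0.5 percentage points)

- target, in percent of the starting material first charged, at 2.0 h
- what to do for the largest gain in target; "none" if nothing gains more than 2 percentage points (delta / zeta / beta / none)
- target present, with what was taken out counted in, in percent of the starting material first charged, after delta
- target present, with what was taken out counted in, in percent of the starting material first charged, after beta

- delta: at 2.0 h raise the temperature by 15 K, then wait 4.0 h
- zeta: at 2.0 h take out 90% of the target then present, then wait 4.0 h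
- beta: change nothing and wait 4.0 h more

- percent here means starting material units held: one self-condensation product counts as two
- what is taken out of target is counted as made
- candidate steps: partner + other conformer -> isomer of the product A; starting material <-> other conformer; 2 starting material -> self-condensation product; target <-> isomer of the product B; starting material + partner -> target

I read the readings as a ladder. The first rung is over before anyone looks: target reads 17.1% by 25.0 min in the dusk flask, and 2.8% by 50.0 min in the midnight flask at −15 °C. The second rung is a plateau. Dusk readings stay near 16.7% up to 120 min, and midnight readings stay near 2.67% up to 240 min, with no trend beyond the scatter of 0.5 percentage points. So I expect beta to return the plateau, and I put the dusk flask at 16.7% now. The third rung is the further wait, ten times the 25.0 min of the first reading, which leaves room for a new plateau if target and isomer of the product B are in equilibrium.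

A plateau is a pair of odds, target against everything else: 0.201 at dusk, 0.0275 at midnight. Their ratio, the odds step for 15 K, is 7.32. One more step gives odds of 1.47, which is 59.5% target after delta if the pair holds every molecule. I choose delta, and I take that figure as a ceiling.

The forecast gives 16.7% now (16.2% to 17.2%), 16.7% after beta, and delta as the choice, with 45% (16% to 58%). That range is wide for a stated reason: “these data cannot separate them”. My ceiling stands above its central figure.

The flask gives 16.5% now, 16.5% after beta and 51.5% after delta. So delta gains 35 points, against 12 points for zeta.

    partner + other conformer → isomer of the product A (k = 0.00310 L mol⁻¹ s⁻¹, Ea = 43.0 kJ mol⁻¹)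
    starting material ⇌ other conformer (K = 1.70, k = 0.0150 s⁻¹, Ea = 78.0 kJ mol⁻¹, ΔH = −33.0 kJ mol⁻¹)
    2 starting material → self-condensation product (k = 0.0110 L mol⁻¹ s⁻¹, Ea = 61.0 kJ mol⁻¹)
    target ⇌ isomer of the product B (K = 3.50, k = 0.0670 s⁻¹, Ea = 75.0 kJ mol⁻¹, ΔH = −90.0 kJ mol⁻¹)
    starting material + partner → target (k = 0.0200 L mol⁻¹ s⁻¹, Ea = 56.0 kJ mol⁻¹)
    (constants at 0 °C)

The target and isomer of the product B pair relaxes with a half-life of 0.134 min, shorter than the 0.27 min in which starting material goes to target at 0.212 min. At 120 min the flask holds 16.5% target and 57.8% isomer of the product B, a pool of 74.3% and a ratio of 0.286. One odds step on that ratio gives 50.3% target, against 51.5%. For the same flask run at 25 °C, 1.67 steps give a ratio of 7.89; computed, it holds 70.3% target and 8.87% isomer of the product B, a ratio of 7.93.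

The readings were generated by integration for substances that don't exist; the scatter is artificial.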